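# Proposed synthesis of (3R)-3-[3,4-dihydroxy-2-methoxy-5-(2-methylbut-3-en-2-yl)phenyl]chroman-7-ol (CNP0167796.1)

## Analysis of the target

The target is an isoflavan: a chroman (benzene ring A fused to the dihydropyran ring C, atoms O1, C2, C3, C4, C4a to C8a) with a free phenol at C7 and a pentasubstituted aryl group, ring B, on C3. C3 is the only stereocentre and is (R). It is a tertiary benzylic CH between two methylene groups (C2 on O1, C4 on C4a), so no neighbouring stereocentre or carbonyl group can relay its configuration; a reagent or catalyst must set it. Ring B carries three adjacent oxygens with different fates (OMe at C2', free OH at C3' and C4') and a 2-methylbut-3-en-2-yl (reverse prenyl) group at C5', next to the C4' hydroxyl. The sensitive groups are the catechol (oxidation to the ortho-quinone in air or base) and the terminal alkene, which rules out hydrogenation once present and can take up the neighbouring C4' hydroxyl under strong acid. The difficulty lies in an isolated stereocentre remote from any directing group, three phenols that must be told apart from one methyl ether, and a quaternary benzylic carbon on a crowded ring. The strategy rests on the unit O1–C2–C3 with ring B on C3: O1 sits on the terminal carbon and hydrogen on the aryl-bearing carbon of what would be a 1,1-disubstituted styrene C3=C2, the pattern of an anti-Markovnikov addition of the ring A phenol across that alkene. The C5' substituent ortho to O4' is, in addition, the retron of an aromatic Claisen rearrangement.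

## Retrosynthetic reasoning

**Last step, 19 from 18.** The two methoxymethyl acetals on O3' and O7 are cut last. The catechol is thereby exposed only once, and mild acid in methanol removes acetals without touching a monosubstituted alkene.

**C5'–C(quaternary) bond, 18 from 16, and 16 from 14 and 15.** The reverse prenyl group is ortho to O4', so the bond between C5' and the quaternary carbon is cut by a retro-[3,3] shift to the O4' prenyl ether 16. C5' is the only free ortho position, which makes the forward rearrangement regiochemically unambiguous. Ether 16 comes from phenol 14 and prenyl bromide 15, and 14 from benzyl ether 13 by hydrogenolysis. The benzyl group marks O4' as the one oxygen to be freed after the ring is built. The alkene is introduced only after that hydrogenolysis and after the photochemical step, in which it would be a second site for oxidation and thiyl radical addition.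

**O1–C2 bond and C3–H bond, 13 from 12 (key disconnection).** Cutting O1–C2 and replacing the C3–H bond by a C3=C2 double bond leads to the ortho-allylphenol 12, a constitutional isomer of 13. No other cut of ring C gives a precursor that is an isomer of the product and carries no stereocentre. The forward reaction has to add the phenol oxygen to the terminal carbon (against the Markovnikov sense) and deliver hydrogen to one face of C3. One-electron oxidation of the styrene gives this regiochemistry, because attack at C2 produces the tertiary benzylic C3 radical. A chiral thiol then sets C3 by hydrogen-atom transfer. The thiol is chosen as an arenethiol. An alkanethiol has an S–H bond stronger than the tertiary benzylic C–H bond being formed, so its transfer would be uphill and its thiyl radical could abstract the C3–H bond of 13 again and racemise it.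

**Phenol unmasking and C3=C2 bond, 12 from 11 from 10.** The free phenol of 12 is carried as a triisopropylsilyl ether in 11 and released by fluoride. Acid is avoided because the electron-rich styrene would cyclise in the Markovnikov sense to a dihydrobenzofuran. The alkene is cut to ketone 10 (Wittig methylenation), which brings in C2 as a one-carbon unit.

**C4–C4a bond, 10 from 4 and 9.** The deoxybenzoin 10 is cut between the methylene carbon C4 and ring A. The forward reaction is a palladium-catalysed α-arylation of methyl ketone 4 with aryl bromide 9. This joins the two rings convergently, each with all its oxygens in place, and the acetyl carbon of 4 marks C1' without any aromatic substitution on ring B.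

**Ring B ketone, 4 from 3 from 2 from gallacetophenone 1.** The three hydroxyls of 1 differ in a predictable way: the C4 hydroxyl is the most acidic, the C2 hydroxyl is chelated to the ketone, and the C3 hydroxyl is in between. They are therefore capped in the order O4 (benzyl), O3 (methoxymethyl), O2 (methyl).

**Ring A bromide, 9 from 8 from 7 from 6 from resorcinol monobenzoate 5.** Bromination of 5 para to its free hydroxyl places bromine next to the acylated oxygen. The free oxygen (later O7) is then protected as the acetal, the benzoate is removed and the oxygen next to bromine (later O1) is silylated. The assignment of the two oxygens thus follows from the starting material. Direct mono-protection of a free bromodiphenol would not give it reliably, because there the more acidic hydroxyl next to bromine competes with the less hindered one.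

## Alternatives that were turned down

**Alternative 1:** Three-component conjunctive coupling around C3. The bonds C3–C1' and C4–C4a are cut, and C3 and C4 come from a two-carbon vinyl boron unit. In the forward step a ring B aryl–lithium species adds to the vinyl boronic ester to give a boron ate complex. Pd(OAc)2 with a chiral MandyPhos ligand and a ring A aryl triflate then triggers a 1,2-shift of the ring B aryl group from boron to C3, and reductive elimination joins C4 to C4a, giving the secondary boronate A1.
- For it: the route is fully convergent, and C3 is set by an established class of enantioselective reaction. On the reliability of stereocontrol this alternative is stronger than the chosen route.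
- Against it: the step closes no ring and leaves out C2. A1 still needs a one-carbon homologation of the C–B bond, oxidation, desilylation and ring closure, four operations after the key step.
- Against it: the ring B lithium reagent must already carry the reverse prenyl group, so a pentasubstituted ring B halide has to be made first, and the lithium halide from the exchange interferes with this type of coupling. Both aryl partners are ortho-oxygenated and electron-rich.
- Comparison: the chosen route makes the ring and the stereocentre in one isomerisation from simpler fragments and keeps the alkene out of all organometallic steps. It pays for this with an unproven enantioselective step.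

**Alternative 2:** Oxygen-tethered carbene C–H insertion with later cleavage of the tether. The bond C3–C4 is cut. Ring B carries an aryldiazoacetate at C1' and, on O2', a benzyl-type ether whose CH2 is C4 and whose aryl group is ring A. Rh2(S-PTTL)4, dirhodium tetrakis[N-phthaloyl-(S)-tert-leucinate], forms the carbene at C3, which inserts into the benzylic C–H bond and gives the cis-dihydrobenzofuran A2.
- For it: asymmetric intramolecular C–H insertion to cis-2-aryl-2,3-dihydrobenzofuran-3-carboxylates is a well-established reaction type, so stereocontrol at C3 is better founded than in the chosen route.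
- Against it: the five-membered ring of A2 is not in the target. The benzylic O2'–C4 bond must be cut reductively, and hydrogenolysis would also reduce the terminal alkene of the reverse prenyl group.
- Against it: O2' must then be methylated, the ester reduced to the C2 alcohol and ring C closed, at least five operations after the key step. Throughout them C3 is α to an ester and benzylic, hence open to epimerisation.
- Against it: the carbene can also cyclopropanate the vinyl group, and the second stereocentre made in A2 is thrown away.
- Comparison: the chosen route builds no sacrificial ring, and its stereocentre is never acidic.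

**Alternative 3:** Ammonium enolate plus ortho-quinone methide annulation. The bonds C3–C4 and O1–C2 are cut. The ring B arylacetic acid is activated as a mixed anhydride and converted by the isothiourea HyperBTM into a chiral ammonium enolate. This adds to the ring A ortho-quinone methide, released by base from a 2-(sulfonylmethyl)phenol, and lactonisation gives the dihydrocoumarin A3.
- For it: like the chosen route it closes the pyran ring and sets C3 in one catalytic step. It does so convergently through a C–C bond and with a known organocatalytic platform, so it is as strong as the chosen route on ring formation and stronger on precedent.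
- Against it: C4 is unsubstituted here. The parent methide is short-lived and oligomerises, and the annulation is best established for substituted methides.
- Against it: the only stereocentre of A3 is α to an aryl ester and benzylic, hence very acidic, and sits in a basic medium, so loss of configuration is a real danger.
- Against it: C2 is at the wrong oxidation level. The lactone must be reduced to the diol and ring C closed again, two to three more steps.
- Comparison: the chosen route reaches the chroman oxidation level directly and gives a configurationally robust C3.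

Key step: step 11

Assumption: the face of the C3 radical that a given enantiomer of 2'-methoxy-1,1'-binaphthalene-2-thiol serves cannot be derived from first principles. The route is written with whichever of the two equally accessible enantiomers turns out to favour the (R)-chroman.

## Route

Step 1
Reactants: 1 gallacetophenone, 1-(2,3,4-trihydroxyphenyl)ethan-1-one
Product: 2 1-[4-(benzyloxy)-2,3-dihydroxyphenyl]ethan-1-one
Conditions: BnBr (1.05 equiv), Li2CO3, DMF, 50 °C
Reagents that add atoms: benzyl bromide, BrCc1ccccc1
Why: Williamson etherification under a weak carbonate base: the C4 hydroxyl, para to the acetyl group, is the most acidic, while the C2 hydroxyl is locked in a hydrogen bond to the ketone, so one benzyl group should go to O4.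

Step 2
Reactants: 2 1-[4-(benzyloxy)-2,3-dihydroxyphenyl]ethan-1-one
Product: 3 1-[4-(benzyloxy)-2-hydroxy-3-(methoxymethoxy)phenyl]ethan-1-one
Conditions: MOMCl (1.1 equiv), iPr2NEt, CH2Cl2, 0 °C to rt
Reagents that add atoms: chloromethyl methyl ether, COCCl
Why: Acetal formation (MOM protection) with an amine base: the C2 hydroxyl stays hydrogen-bonded to the carbonyl group and is much less nucleophilic, so the C3 hydroxyl should react first.

Step 3
Reactants: 3 1-[4-(benzyloxy)-2-hydroxy-3-(methoxymethoxy)phenyl]ethan-1-one
Product: 4 1-[4-(benzyloxy)-2-methoxy-3-(methoxymethoxy)phenyl]ethan-1-one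
Conditions: MeI, K2CO3, DMF, 40 °C
Reagents that add atoms: iodomethane, CI
Why: Williamson methylation of the last, chelated phenol; carbonate in DMF is basic enough to break the hydrogen bond but not to enolise and alkylate the methyl ketone.

Step 4
Reactants: 5 3-hydroxyphenyl benzoate (resorcinol monobenzoate)
Product: 6 2-bromo-5-hydroxyphenyl benzoate
Conditions: NBS (1.0 equiv), MeCN, −10 °C to rt
Reagents that add atoms: N-bromosuccinimide, O=C1CCC(=O)N1Br
Why: Electrophilic aromatic bromination directed by the free hydroxyl, the strongest donor on the ring, to its para position; this fixes bromine ortho to the acylated oxygen (the later O1) and para to the free oxygen (the later O7).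

Step 5
Reactants: 6 2-bromo-5-hydroxyphenyl benzoate
Product: 7 2-bromo-5-(methoxymethoxy)phenyl benzoate
Conditions: MOMCl, iPr2NEt, CH2Cl2, 0 °C to rt
Reagents that add atoms: chloromethyl methyl ether, COCCl
Why: MOM acetal formation on the only free phenol; the aryl benzoate is stable to the hindered amine base.

Step 6
Reactants: 7 2-bromo-5-(methoxymethoxy)phenyl benzoate
Product: 8 2-bromo-5-(methoxymethoxy)phenol
Conditions: K2CO3 (0.5 equiv), MeOH, rt
Reagents that add atoms: none
Why: Base-catalysed transesterification of the activated aryl ester to methyl benzoate; the MOM acetal and the aryl bromide are inert to carbonate in methanol.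

Step 7
Reactants: 8 2-bromo-5-(methoxymethoxy)phenol
Product: 9 [2-bromo-5-(methoxymethoxy)phenoxy]tri(propan-2-yl)silane
Conditions: iPr3SiCl, imidazole, DMF, rt
Reagents that add atoms: chlorotri(propan-2-yl)silane, CC(C)[Si](Cl)(C(C)C)C(C)C
Why: Silylation of the phenol; the bulky triisopropylsilyl ether is chosen because it should tolerate the alkoxide and ylide bases of the next two steps and is later removed by fluoride without acid.

Step 8
Reactants: 4 1-[4-(benzyloxy)-2-methoxy-3-(methoxymethoxy)phenyl]ethan-1-one; 9 [2-bromo-5-(methoxymethoxy)phenoxy]tri(propan-2-yl)silane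
Product: 10 1-[4-(benzyloxy)-2-methoxy-3-(methoxymethoxy)phenyl]-2-{4-(methoxymethoxy)-2-[tri(propan-2-yl)silyloxy]phenyl}ethan-1-one
Conditions: Pd2(dba)3 (2.5 mol %), tBu3P·HBF4 (10 mol %), NaOtBu (2.2 equiv), THF, 50 °C
Reagents that add atoms: none
Why: Palladium-catalysed α-arylation of a ketone enolate with an aryl bromide (zerovalent palladium, bulky electron-rich phosphine) forms the C4–C4a bond; the product is more acidic than 4 and is held as its enolate, which prevents a second arylation, and ortho-oxygenated aryl bromides are established partners in this reaction.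

Step 9
Reactants: 10 1-[4-(benzyloxy)-2-methoxy-3-(methoxymethoxy)phenyl]-2-{4-(methoxymethoxy)-2-[tri(propan-2-yl)silyloxy]phenyl}ethan-1-one
Product: 11 (2-{2-[4-(benzyloxy)-2-methoxy-3-(methoxymethoxy)phenyl]prop-2-en-1-yl}-5-(methoxymethoxy)phenoxy)tri(propan-2-yl)silane
Conditions: Ph3PCH3Br, NaN(SiMe3)2, THF, 0 °C to rt
Reagents that add atoms: methyltriphenylphosphonium bromide, C[P+](c1ccccc1)(c1ccccc1)c1ccccc1.[Br-]
Why: Wittig methylenation installs C2 as the terminal alkene carbon; enolisation of the ketone by the ylide is reversible while oxaphosphetane formation is not, and the amide base at low temperature limits migration of the new double bond into conjugation with ring A.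

Step 10
Reactants: 11 (2-{2-[4-(benzyloxy)-2-methoxy-3-(methoxymethoxy)phenyl]prop-2-en-1-yl}-5-(methoxymethoxy)phenoxy)tri(propan-2-yl)silane
Product: 12 2-{2-[4-(benzyloxy)-2-methoxy-3-(methoxymethoxy)phenyl]prop-2-en-1-yl}-5-(methoxymethoxy)phenol
Conditions: Bu4NF, AcOH, THF, 0 °C
Reagents that add atoms: none
Why: Fluoride cleaves the aryl silyl ether; acetic acid buffers the phenoxide so that the 1,1-disubstituted alkene does not migrate, and no acid strong enough to cause Markovnikov cyclisation or acetal loss is present.

Step 11
Reactants: 12 2-{2-[4-(benzyloxy)-2-methoxy-3-(methoxymethoxy)phenyl]prop-2-en-1-yl}-5-(methoxymethoxy)phenol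
Product: 13 (3R)-3-[4-(benzyloxy)-2-methoxy-3-(methoxymethoxy)phenyl]-7-(methoxymethoxy)-3,4-dihydro-2H-chromene
Conditions: 9-mesityl-10-methylacridinium tetrafluoroborate (5 mol %), 2'-methoxy-1,1'-binaphthalene-2-thiol (20 mol %, enantiomer giving the (3R)-chroman), ClCH2CH2Cl, 450 nm LEDs, 0 °C, argon
Reagents that add atoms: none
Why: Proposed new method: the excited acridinium, a strong one-electron oxidant, should oxidise the α-aryl styrene of 12, whose radical cation is stabilised by the trioxygenated ring B; the ring A phenol oxygen attacks the unsubstituted terminus C2 in a 6-endo-trig closure that forms O1–C2 and the dihydropyran ring and, after loss of the proton, leaves a tertiary benzylic radical at C3. The arenethiol (S–H about 79 kcal/mol, against about 84 for the new C3–H bond) then transfers hydrogen irreversibly to this radical, and the arylthiyl radical is reduced by the acridine radical to the thiolate, which takes up the proton, so that the step is a redox-neutral isomerisation. The closest known reaction types are the acridinium-photocatalysed anti-Markovnikov hydroetherification of alkenols with achiral hydrogen donors and the enantioselective hydrogen-atom transfer from chiral thiols to prochiral carbon radicals; their combination with a phenol nucleophile and a tertiary benzylic radical is not established. The C3 stereocentre is set in the hydrogen transfer alone: the binaphthyl wall next to the S–H bond has to distinguish the two faces of the planar radical, which differ in the placement of the O1–C2 arm, the C4–C4a arm and the ortho-methoxy group of ring B. The step needs anti-Markovnikov regioselectivity (6-endo over 5-exo), which the polarity of the radical cation secures because only attack at C2 produces the benzylic radical, and it needs chemoselective oxidation of the alkene, which conjugation with ring B and the masking of every other phenol secure. An arenethiol is used in place of an alkanethiol because its thiyl radical is too weak to abstract the C3–H bond of 13 again and erode the configuration.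

Step 12
Reactants: 13 (3R)-3-[4-(benzyloxy)-2-methoxy-3-(methoxymethoxy)phenyl]-7-(methoxymethoxy)-3,4-dihydro-2H-chromene
Product: 14 3-methoxy-2-(methoxymethoxy)-4-[(3R)-7-(methoxymethoxy)-3,4-dihydro-2H-chromen-3-yl]phenol
Conditions: H2 (1 atm), Pd/C, EtOAc, rt
Reagents that add atoms: none
Why: Catalytic hydrogenolysis of the benzyl ether frees only O4'; the MOM acetals, the methyl ether and C3 (which has no C–O bond) are untouched, and no alkene is present at this stage.

Step 13
Reactants: 14 3-methoxy-2-(methoxymethoxy)-4-[(3R)-7-(methoxymethoxy)-3,4-dihydro-2H-chromen-3-yl]phenol; 15 prenyl bromide, 1-bromo-3-methylbut-2-ene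
Product: 16 (3R)-3-{2-methoxy-3-(methoxymethoxy)-4-[(3-methylbut-2-en-1-yl)oxy]phenyl}-7-(methoxymethoxy)-3,4-dihydro-2H-chromene
Conditions: K2CO3, acetone, 50 °C
Reagents that add atoms: none
Why: Williamson O-allylation of the phenol with a primary allylic bromide; carbonate in a polar aprotic solvent favours O- over C-alkylation.

Step 14
Reactants: 16 (3R)-3-{2-methoxy-3-(methoxymethoxy)-4-[(3-methylbut-2-en-1-yl)oxy]phenyl}-7-(methoxymethoxy)-3,4-dihydro-2H-chromene
Product: 18 3-methoxy-2-(methoxymethoxy)-4-[(3R)-7-(methoxymethoxy)-3,4-dihydro-2H-chromen-3-yl]-6-(2-methylbut-3-en-2-yl)phenol, via ortho-dienone 17 (not isolated)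
Conditions: PhNEt2, 185 °C, sealed tube, argon
Reagents that add atoms: none
Why: Aromatic Claisen rearrangement: the [3,3] shift moves the allyl group to C5', the only free ortho position, with allylic transposition, so that the quaternary carbon becomes bonded to the ring, and dienone 17 tautomerises to the phenol. Migration towards C3' gives a blocked dienone that can only revert, the para position C1' is substituted, and the basic amine solvent protects the acetals.

Step 15
Reactants: 18 3-methoxy-2-(methoxymethoxy)-4-[(3R)-7-(methoxymethoxy)-3,4-dihydro-2H-chromen-3-yl]-6-(2-methylbut-3-en-2-yl)phenol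
Product: 19 (3R)-3-[3,4-dihydroxy-2-methoxy-5-(2-methylbut-3-en-2-yl)phenyl]-3,4-dihydro-2H-chromen-7-ol
Conditions: HCl (1 M in MeOH), 40 °C, argon
Reagents that add atoms: none
Why: Acid-catalysed acetal exchange with methanol removes both MOM groups as dimethoxymethane; dilute acid at moderate temperature should not protonate a monosubstituted alkene, and argon protects the catechol from oxidation.

## Compound list

1 | 1-(2,3,4-trihydroxyphenyl)ethan-1-one (gallacetophenone) | CC(=O)c1ccc(O)c(O)c1O | starting material
2 | 1-[4-(benzyloxy)-2,3-dihydroxyphenyl]ethan-1-one | CC(=O)c1ccc(OCc2ccccc2)c(O)c1O | intermediate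
3 | 1-[4-(benzyloxy)-2-hydroxy-3-(methoxymethoxy)phenyl]ethan-1-one | CC(=O)c1ccc(OCc2ccccc2)c(OCOC)c1O | intermediate
4 | 1-[4-(benzyloxy)-2-methoxy-3-(methoxymethoxy)phenyl]ethan-1-one | CC(=O)c1ccc(OCc2ccccc2)c(OCOC)c1OC | intermediate
5 | 3-hydroxyphenyl benzoate (resorcinol monobenzoate) | O=C(Oc1cccc(O)c1)c1ccccc1 | starting material
6 | 2-bromo-5-hydroxyphenyl benzoate | O=C(Oc1cc(O)ccc1Br)c1ccccc1 | intermediate
7 | 2-bromo-5-(methoxymethoxy)phenyl benzoate | O=C(Oc1cc(OCOC)ccc1Br)c1ccccc1 | intermediate
8 | 2-bromo-5-(methoxymethoxy)phenol | Oc1cc(OCOC)ccc1Br | intermediate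
9 | [2-bromo-5-(methoxymethoxy)phenoxy]tri(propan-2-yl)silane | CC(C)[Si](Oc1cc(OCOC)ccc1Br)(C(C)C)C(C)C | intermediate
10 | 1-[4-(benzyloxy)-2-methoxy-3-(methoxymethoxy)phenyl]-2-{4-(methoxymethoxy)-2-[tri(propan-2-yl)silyloxy]phenyl}ethan-1-one | COc1c(OCOC)c(OCc2ccccc2)ccc1C(=O)Cc1ccc(OCOC)cc1O[Si](C(C)C)(C(C)C)C(C)C | intermediate
11 | (2-{2-[4-(benzyloxy)-2-methoxy-3-(methoxymethoxy)phenyl]prop-2-en-1-yl}-5-(methoxymethoxy)phenoxy)tri(propan-2-yl)silane | C=C(Cc1ccc(OCOC)cc1O[Si](C(C)C)(C(C)C)C(C)C)c1ccc(OCc2ccccc2)c(OCOC)c1OC | intermediate
12 | 2-{2-[4-(benzyloxy)-2-methoxy-3-(methoxymethoxy)phenyl]prop-2-en-1-yl}-5-(methoxymethoxy)phenol | C=C(Cc1ccc(OCOC)cc1O)c1ccc(OCc2ccccc2)c(OCOC)c1OC | intermediate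
13 | (3R)-3-[4-(benzyloxy)-2-methoxy-3-(methoxymethoxy)phenyl]-7-(methoxymethoxy)-3,4-dihydro-2H-chromene | COc1c(OCOC)c(OCc2ccccc2)ccc1[C@@H]1COc2cc(OCOC)ccc2C1 | intermediate
14 | 3-methoxy-2-(methoxymethoxy)-4-[(3R)-7-(methoxymethoxy)-3,4-dihydro-2H-chromen-3-yl]phenol | COc1c(OCOC)c(O)ccc1[C@@H]1COc2cc(OCOC)ccc2C1 | intermediate
15 | 1-bromo-3-methylbut-2-ene (prenyl bromide) | CC(C)=CCBr | starting material
16 | (3R)-3-{2-methoxy-3-(methoxymethoxy)-4-[(3-methylbut-2-en-1-yl)oxy]phenyl}-7-(methoxymethoxy)-3,4-dihydro-2H-chromene | COc1c(OCOC)c(OCC=C(C)C)ccc1[C@@H]1COc2cc(OCOC)ccc2C1 | intermediate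
17 | 3-methoxy-2-(methoxymethoxy)-4-[(3R)-7-(methoxymethoxy)-3,4-dihydro-2H-chromen-3-yl]-6-(2-methylbut-3-en-2-yl)cyclohexa-2,4-dien-1-one (both epimers at the ring carbon C6, not isolated) | C=CC(C)(C)C1C=C([C@@H]2COc3cc(OCOC)ccc3C2)C(OC)=C(OCOC)C1=O | intermediate
18 | 3-methoxy-2-(methoxymethoxy)-4-[(3R)-7-(methoxymethoxy)-3,4-dihydro-2H-chromen-3-yl]-6-(2-methylbut-3-en-2-yl)phenol | C=CC(C)(C)c1cc([C@@H]2COc3cc(OCOC)ccc3C2)c(OC)c(OCOC)c1O | intermediate
19 | (3R)-3-[3,4-dihydroxy-2-methoxy-5-(2-methylbut-3-en-2-yl)phenyl]-3,4-dihydro-2H-chromen-7-ol | C=CC(C)(C)c1cc([C@@H]2COc3cc(O)ccc3C2)c(OC)c(O)c1O | target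

## Step count and least certain steps

Total step count: 15. Longest linear sequence: 12 steps (steps 4 to 15, from 5). The ring B branch (steps 1 to 3) joins at step 8.

**Step 11 (key step, proposed new method).**
- What may go wrong: poor facial selectivity in the hydrogen transfer, because a single aryl wall may not tell apart two faces that differ only in two methylene arms and a remote methoxy group.
- Also possible: anti-Markovnikov addition of the arylthiyl radical to the styrene, which consumes the thiol; abstraction of the doubly activated C4 hydrogen by the thiyl radical, which moves the double bond into conjugation with ring A; and acid-promoted 5-exo Markovnikov closure.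
- Fallback by known chemistry, from 11 back to 13:
  - Cobalt-catalysed enantioselective hydroboration of the 1,1-disubstituted aryl alkene with pinacolborane (CoCl2 complex of a chiral iminopyridine–oxazoline ligand, activated with NaBHEt3, ligand antipode chosen for the R series) should give the primary boronate {2-[(2R)-2-[4-(benzyloxy)-2-methoxy-3-(methoxymethoxy)phenyl]-3-(4,4,5,5-tetramethyl-1,3,2-dioxaborolan-2-yl)propyl]-5-(methoxymethoxy)phenoxy}tri(propan-2-yl)silane F1.
  - Oxidation with NaBO3 in aqueous THF gives (2R)-2-[4-(benzyloxy)-2-methoxy-3-(methoxymethoxy)phenyl]-3-{4-(methoxymethoxy)-2-[tri(propan-2-yl)silyloxy]phenyl}propan-1-ol F2.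
  - Bu4NF frees the phenol to give 2-{(2R)-2-[4-(benzyloxy)-2-methoxy-3-(methoxymethoxy)phenyl]-3-hydroxypropyl}-5-(methoxymethoxy)phenol F3.
  - A Mitsunobu etherification (PPh3, diisopropyl azodicarboxylate) closes O1–C2 at the primary carbon to 13 without touching C3.

**Step 14.**
- What may go wrong: further reaction of the ortho-(1,1-dimethylallyl)phenol at the high temperature by the abnormal Claisen pathway (hydrogen shift through a spirocyclopropane dienone), and thermal loss of the prenyl group as isoprene, which returns 14.
- Fallback, from 14 to 19 without a sigmatropic step: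
  - Ortho-bromination of 14 with NBS at low temperature gives 6-bromo-3-methoxy-2-(methoxymethoxy)-4-[(3R)-7-(methoxymethoxy)-3,4-dihydro-2H-chromen-3-yl]phenol F4.
  - MOM protection gives (3R)-3-[5-bromo-2-methoxy-3,4-bis(methoxymethoxy)phenyl]-7-(methoxymethoxy)-3,4-dihydro-2H-chromene F5.
  - A γ-selective Suzuki–Miyaura coupling with 3-methylbut-2-en-1-ylboronic acid pinacol ester (Pd(OAc)2, bulky biarylphosphine, K3PO4) forms the quaternary benzylic carbon by allyl transposition and gives (3R)-3-[2-methoxy-3,4-bis(methoxymethoxy)-5-(2-methylbut-3-en-2-yl)phenyl]-7-(methoxymethoxy)-3,4-dihydro-2H-chromene F6.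
  - HCl in methanol removes the three acetals to give 19.

**Step 8.**
- What may go wrong: slow coupling of two ortho-oxygenated, electron-rich partners, transfer or loss of the silyl group under the alkoxide base, and a second arylation.
- Fallback with reversed polarity, from 4 and 9 back to 10:
  - Ketone 4 is converted (LiN(SiMe3)2, Me3SiCl) into ({1-[4-(benzyloxy)-2-methoxy-3-(methoxymethoxy)phenyl]ethenyl}oxy)trimethylsilane F7.
  - NBS converts F7 into 2-bromo-1-[4-(benzyloxy)-2-methoxy-3-(methoxymethoxy)phenyl]ethan-1-one F8.
  - Bromide 9 undergoes Miyaura borylation (bis(pinacolato)diboron, Pd(dppf)Cl2, KOAc) to [5-(methoxymethoxy)-2-(4,4,5,5-tetramethyl-1,3,2-dioxaborolan-2-yl)phenoxy]tri(propan-2-yl)silane F9.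
  - A Suzuki–Miyaura coupling of F8 with F9 (Pd(PPh3)4, K3PO4) forms the C4–C4a bond of 10 without a strong base.

**Step 9.**
- What may go wrong: enolisation of the doubly activated methylene by the ylide, leading to incomplete conversion, and base-induced migration of the new double bond to the stilbene position.
- Fallback, from 10 back to 11:
  - (Trimethylsilyl)methyllithium premixed with anhydrous CeCl3 adds to ketone 10 as a weakly basic organocerium reagent to give 2-[4-(benzyloxy)-2-methoxy-3-(methoxymethoxy)phenyl]-1-{4-(methoxymethoxy)-2-[tri(propan-2-yl)silyloxy]phenyl}-3-(trimethylsilyl)propan-2-ol F10.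
  - KH in THF brings about the elimination (Peterson olefination) to 11, the position of silicon fixing the double bond at the terminus.

## Further compounds

F1 | step 11 | {2-[(2R)-2-[4-(benzyloxy)-2-methoxy-3-(methoxymethoxy)phenyl]-3-(4,4,5,5-tetramethyl-1,3,2-dioxaborolan-2-yl)propyl]-5-(methoxymethoxy)phenoxy}tri(propan-2-yl)silane | CC1(C)OB(C[C@H](Cc2ccc(OCOC)cc2O[Si](C(C)C)(C(C)C)C(C)C)c2ccc(OCc3ccccc3)c(OCOC)c2OC)OC1(C)C
F2 | step 11 | (2R)-2-[4-(benzyloxy)-2-methoxy-3-(methoxymethoxy)phenyl]-3-{4-(methoxymethoxy)-2-[tri(propan-2-yl)silyloxy]phenyl}propan-1-ol | OC[C@H](Cc1ccc(OCOC)cc1O[Si](C(C)C)(C(C)C)C(C)C)c1ccc(OCc2ccccc2)c(OCOC)c1OC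
F3 | step 11 | 2-{(2R)-2-[4-(benzyloxy)-2-methoxy-3-(methoxymethoxy)phenyl]-3-hydroxypropyl}-5-(methoxymethoxy)phenol | OC[C@H](Cc1ccc(OCOC)cc1O)c1ccc(OCc2ccccc2)c(OCOC)c1OC
F4 | step 14 | 6-bromo-3-methoxy-2-(methoxymethoxy)-4-[(3R)-7-(methoxymethoxy)-3,4-dihydro-2H-chromen-3-yl]phenol | COc1c(OCOC)c(O)c(Br)cc1[C@@H]1COc2cc(OCOC)ccc2C1
F5 | step 14 | (3R)-3-[5-bromo-2-methoxy-3,4-bis(methoxymethoxy)phenyl]-7-(methoxymethoxy)-3,4-dihydro-2H-chromene | COc1c(OCOC)c(OCOC)c(Br)cc1[C@@H]1COc2cc(OCOC)ccc2C1
F6 | step 14 | (3R)-3-[2-methoxy-3,4-bis(methoxymethoxy)-5-(2-methylbut-3-en-2-yl)phenyl]-7-(methoxymethoxy)-3,4-dihydro-2H-chromene | C=CC(C)(C)c1cc([C@@H]2COc3cc(OCOC)ccc3C2)c(OC)c(OCOC)c1OCOC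
F7 | step 8 | ({1-[4-(benzyloxy)-2-methoxy-3-(methoxymethoxy)phenyl]ethenyl}oxy)trimethylsilane | C=C(O[Si](C)(C)C)c1ccc(OCc2ccccc2)c(OCOC)c1OC
F8 | step 8 | 2-bromo-1-[4-(benzyloxy)-2-methoxy-3-(methoxymethoxy)phenyl]ethan-1-one | O=C(CBr)c1ccc(OCc2ccccc2)c(OCOC)c1OC
F9 | step 8 | [5-(methoxymethoxy)-2-(4,4,5,5-tetramethyl-1,3,2-dioxaborolan-2-yl)phenoxy]tri(propan-2-yl)silane | CC(C)[Si](Oc1cc(OCOC)ccc1B2OC(C)(C)C(C)(C)O2)(C(C)C)C(C)C
F10 | step 9 | 2-[4-(benzyloxy)-2-methoxy-3-(methoxymethoxy)phenyl]-1-{4-(methoxymethoxy)-2-[tri(propan-2-yl)silyloxy]phenyl}-3-(trimethylsilyl)propan-2-ol (racemic) | C[Si](C)(C)CC(O)(Cc1ccc(OCOC)cc1O[Si](C(C)C)(C(C)C)C(C)C)c1ccc(OCc2ccccc2)c(OCOC)c1OC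
A1 | alternative 1 | 2-[(1R)-2-{2-[(tert-butyldimethylsilyl)oxy]-4-(methoxymethoxy)phenyl}-1-[2-methoxy-3,4-bis(methoxymethoxy)-5-(2-methylbut-3-en-2-yl)phenyl]ethyl]-4,4,5,5-tetramethyl-1,3,2-dioxaborolane | COc1c(OCOC)c(OCOC)c(C(C)(C)C=C)cc1[C@@H](Cc1ccc(OCOC)cc1O[Si](C)(C)C(C)(C)C)B1OC(C)(C)C(C)(C)O1
A2 | alternative 2 | methyl (2R,3S)-2-{2-[(tert-butyldimethylsilyl)oxy]-4-(methoxymethoxy)phenyl}-6,7-bis(methoxymethoxy)-5-(2-methylbut-3-en-2-yl)-2,3-dihydro-1-benzofuran-3-carboxylate (cis) | COC(=O)[C@@H]1[C@H](c2ccc(OCOC)cc2O[Si](C)(C)C(C)(C)C)Oc2c1cc(C(C)(C)C=C)c(OCOC)c2OCOC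
A3 | alternative 3 | (3R)-3-[2-methoxy-3,4-bis(methoxymethoxy)-5-(2-methylbut-3-en-2-yl)phenyl]-7-(methoxymethoxy)-3,4-dihydro-2H-chromen-2-one | O=C1Oc2cc(OCOC)ccc2C[C@@H]1c3cc(C(C)(C)C=C)c(OCOC)c(OCOC)c3OC
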